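**Assumptions (one line):** 11-bromo-1-undecene, 2-phenylethylmagnesium bromide, ethyl (E)-4-oxopent-2-enoate and methallylmagnesium chloride are commercially available. The cinchona primary-amine catalyst enantiomer is chosen to give the (2S,3S)-epoxide.

**Retrosynthetic overview**
1. The THF ring is closed last, by 5-exo Markovnikov hydroalkoxylation of a trisubstituted alkene with the Cd–OH of a cis-β-hydroxy-γ-lactone. This sets the quaternary ether carbon Ca under convex-face control.
2. The γ-lactone is formed before the THF, from a syn-diol ester. The trisubstituted alkene comes from cross-metathesis of a methallyl group with 13-phenyltridec-1-ene.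
3. The syn-diol ester comes from chelation-controlled methallylation of an α,β-epoxy ketone (setting Cc), followed by regioselective SmI2 cleavage of the epoxide C–O bond α to the ester.
4. The epoxy ketoester comes from organocatalytic asymmetric epoxidation of ethyl (E)-4-oxopent-2-enoate, which sets the first stereocenter (Cd).

**Route**

**Step 1**
Reactants: 1 (11-bromo-1-undecene), 2 (2-phenylethylmagnesium bromide)
Product: 3 (13-phenyltridec-1-ene)
Conditions: Li2CuCl4 (3 mol %), THF, 0 °C → rt
Reagents that add atoms: none
Why: Cu-catalysed Kumada alkyl–alkyl coupling joins the two C(sp3) fragments and leaves the terminal alkene intact, giving the cross-metathesis partner.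

**Step 2**
Reactants: 4 (ethyl (E)-4-oxopent-2-enoate)
Product: 5 (ethyl (2S,3S)-3-acetyloxirane-2-carboxylate, trans)
Conditions: 9-amino-9-deoxy-epi-hydroquinine (10 mol %), TFA (20 mol %), 30 % aq. H2O2 (2 equiv), THF, 25 °C
Reagents that add atoms: hydrogen peroxide, OO (adds one O)
Why: Primary-amine iminium activation of the ketone followed by H2O2 conjugate addition and ring closure (organocatalytic Weitz–Scheffer epoxidation) gives the trans-epoxide; the catalyst sets Cd as S, and Ce is erased later.

**Step 3**
Reactants: 5 and 6 (methallylmagnesium chloride)
Product: 7 (ethyl (2S,3S)-3-[(2S)-2-hydroxy-4-methylpent-4-en-2-yl]oxirane-2-carboxylate)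
Conditions: 6 (1.1 equiv), MgBr2·OEt2 (1 equiv), CH2Cl2/THF 4:1, −78 °C
Reagents that add atoms: none (6 is the reactant listed above)
Why: Mg chelation of the ketone and epoxide oxygens directs methallyl attack to the face carrying H rather than the epoxide carbon Ce (Cram-chelate 1,2-addition), which gives Cc = S, the syn relationship needed for the cis-fused bicycle.

**Step 4**
Reactants: 7
Product: 8 (ethyl (3S,4S)-3,4-dihydroxy-4,6-dimethylhept-6-enoate)
Conditions: SmI2 (2.5 equiv), THF/MeOH, −78 → 0 °C
Reagents that add atoms: none (MeOH supplies only H)
Why: SmI2 reductive opening of α,β-epoxy esters cleaves the C–O bond α to the ester, so Ce becomes CH2 and Cd keeps its oxygen and configuration.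

**Step 5**
Reactants: 8
Product: 9 ((4S,5S)-4-hydroxy-5-methyl-5-(2-methylallyl)dihydrofuran-2(3H)-one)
Conditions: TBD (10 mol %), toluene, 60 °C, 4 Å MS
Reagents that add atoms: none (EtOH is lost)
Why: Base-catalysed transesterification closes the γ-lactone through the tertiary OH, with no acid that would touch the alkene, and the syn-diol geometry puts Cd–OH cis to the Cc side chain.

**Step 6**
Reactants: 9 and 3 (3 equiv)
Product: 10 ((4S,5S)-4-hydroxy-5-methyl-5-(2-methyl-14-phenyltetradec-2-en-1-yl)dihydrofuran-2(3H)-one, E/Z mixture)
Conditions: Hoveyda–Grubbs II (5 mol %), CH2Cl2, 40 °C, ethylene vented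
Reagents that add atoms: none (3 is the reactant listed above)
Why: Cross-metathesis converts the 1,1-disubstituted alkene into the trisubstituted alkene; its E/Z ratio does not matter because the next step goes through a tertiary cation.

**Step 7**
Reactants: 10
Product: 11 (plakortone L)
Conditions: TfOH (10 mol %), CH2Cl2, 0 °C → rt
Reagents that add atoms: none (the step is a cycloisomerisation)
Why: Proposed new method: Brønsted-acid protonation of the trisubstituted alkene gives the tertiary Ca cation, which the cis Cd–OH captures in a 5-exo closure to form the 2,2-disubstituted THF fused to the lactone; the closest known reaction is TfOH-catalysed hydroalkoxylation of unactivated alkenols. The cis-fused bicycle places the larger chain on the convex face and the smaller methyl endo, giving Ca = S. The protocol has not been shown to build a fused tertiary ether with diastereocontrol from the ring fusion, and the acyloxy-substituted Cc does not ionise because the adjacent Cd–O is inductively withdrawing.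

**Compound list**
1 | 11-bromo-1-undecene | C=CCCCCCCCCCBr | starting material
2 | 2-phenylethylmagnesium bromide | Br[Mg]CCc1ccccc1 | starting material
3 | 13-phenyltridec-1-ene | C=CCCCCCCCCCCCc1ccccc1 | intermediate (metathesis partner)
4 | ethyl (E)-4-oxopent-2-enoate | CCOC(=O)/C=C/C(C)=O | starting material
5 | ethyl (2S,3S)-3-acetyloxirane-2-carboxylate | CC(=O)[C@H]1O[C@@H]1C(=O)OCC | intermediate
6 | methallylmagnesium chloride | CC(=C)C[Mg]Cl | starting material
7 | ethyl (2S,3S)-3-[(2S)-2-hydroxy-4-methylpent-4-en-2-yl]oxirane-2-carboxylate | CCOC(=O)[C@H]1O[C@@H]1[C@@](C)(O)CC(C)=C | intermediate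
8 | ethyl (3S,4S)-3,4-dihydroxy-4,6-dimethylhept-6-enoate | CCOC(=O)C[C@H](O)[C@@](C)(O)CC(C)=C | intermediate
9 | (4S,5S)-4-hydroxy-5-methyl-5-(2-methylallyl)dihydrofuran-2(3H)-one | C[C@@]1(CC(C)=C)OC(=O)C[C@@H]1O | intermediate
10 | (4S,5S)-4-hydroxy-5-methyl-5-(2-methyl-14-phenyltetradec-2-en-1-yl)dihydrofuran-2(3H)-one | C[C@@]1(CC(C)=CCCCCCCCCCCCc2ccccc2)OC(=O)C[C@@H]1O | intermediate
11 | plakortone L (all-S cis-fused 2,6-dioxabicyclo[3.3.0]octan-3-one) | C[C@]1(CCCCCCCCCCCCc2ccccc2)C[C@]2(C)OC(=O)C[C@@H]2O1 | target

**Totals:** 7 steps in total; longest linear sequence 6 (steps 2–7).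

**Three steps most likely to fail**
1. **Step 7 (proposed new step).** The diastereoselectivity at Ca may be poor, and retro-allylation, alkene isomerisation or lactone ionisation may compete.
   - Fallback: Co(salen)/PhSiH3/N-fluoropyridinium radical-polar-crossover hydroalkoxylation of 10, which is a non-cationic HAT mechanism.
2. **Step 3.** The chelation-controlled addition to the epoxy ketone may give poor dr, because the epoxide oxygen is a weak chelator.
   - Fallback: make the α-hydroxy ketone directly by proline-catalysed α-aminoxylation of ethyl levulinate with PhNO and N–O cleavage, then do the free-OH-chelated methallylation. This gives 8 directly and skips steps 2 and 4.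
3. **Step 6.** The neopentyl-type 1,1-disubstituted alkene may metathesise poorly.
   - Fallback: put the full 2-(12-phenyldodecyl)allyl unit into step 3 as a Barbier allylation reagent (from Cu-catalysed carbomagnesiation of propargyl alcohol, then bromination), so no metathesis is needed and step 7 closes a 1,1-disubstituted alkene.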